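**Plan**

- Retrosynthetic cuts: the phenol O–benzyl bond (last step), C6–C7 (octyl Grignard reagent onto a C5–C6 epoxide), C5–O (oxygen handed over from O3 through a cyclic carbonate, with iodine placed on C6) and C3–C4 (allyl addition to a 3-arylpropanal).
- Enabling feature: O3 and O5 stand 1,3 on the open chain and C6 is the first CH2 of an unbranched tail. A terminal C5=C6 alkene can therefore take oxygen at C5 from a carbonate on O3 through a six-membered 1,3-dioxan-2-one ring (O3–C3–C4–C5–O5 plus the carbonyl carbon), and the iodine left on C6 prepares that carbon for the octyl unit.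
- Forward order: the arylpropyl unit C1–C3 is joined to allyl (C4–C6), the alcohol is converted to its tert-butyl carbonate, IBr closes the only ring of the route, base turns it into the C5–C6 epoxide, octyl (C7–C14) is added at C6, and the benzyl group is removed.
- Stereochemistry: C3 (S) comes from a catalyst-controlled Keck allylation. C5 (R) is relayed from C3 in the chair-like iodocarbonate closure (cis carbonate = syn diol). No later step breaks a bond at either centre.

Key step: step 5

Assumption: atom labels C1–C14 follow the tetradecane chain of the target (C1 benzylic, C3 and C5 the carbinol carbons, C14 the methyl group); the target is the syn (3S,5R) diol.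

**Route**

Step 1
Reactants: 1 dihydroconiferyl alcohol; 2 benzyl bromide
Product: 3 3-[4-(benzyloxy)-3-methoxyphenyl]propan-1-ol
Conditions: BnBr (1.1 equiv), K2CO3, acetone, reflux
Reagents that add atoms: benzyl bromide, BrCc1ccccc1
Why: Williamson etherification in which K2CO3 deprotonates only the phenol, so the primary alcohol stays free.

Step 2
Reactants: 3 3-[4-(benzyloxy)-3-methoxyphenyl]propan-1-ol
Product: 4 3-[4-(benzyloxy)-3-methoxyphenyl]propanal
Conditions: PhI(OAc)2 (1.1 equiv), 2,2,6,6-tetramethylpiperidin-1-oxyl (10 mol%), CH2Cl2, rt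
Reagents that add atoms: none
Why: Oxoammonium-mediated (nitroxyl-catalysed) oxidation of a primary alcohol, which stops at the aldehyde in dry CH2Cl2 and should leave the benzyl ether and the electron-rich ring untouched.

Step 3
Reactants: 4 3-[4-(benzyloxy)-3-methoxyphenyl]propanal; 5 allyltributylstannane
Product: 6 (3S)-1-[4-(benzyloxy)-3-methoxyphenyl]hex-5-en-3-ol
Conditions: (R)-1,1'-bi-2-naphthol (10 mol%), Ti(OiPr)4 (10 mol%), 4 Å MS, CH2Cl2; then 4, allylSnBu3 (1.3 equiv), −20 °C; sat. aq. NaHCO3
Reagents that add atoms: allyltributylstannane, C=CC[Sn](CCCC)(CCCC)CCCC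
Why: Keck asymmetric allylation, in which the titanium Lewis acid formed from Ti(OiPr)4 and (R)-1,1'-bi-2-naphthol activates the aldehyde and steers allyl transfer from the stannane to its Re face, which for this unbranched aldehyde (allyl ranks above the arylethyl chain) sets C3 as S.

Step 4
Reactants: 6 (3S)-1-[4-(benzyloxy)-3-methoxyphenyl]hex-5-en-3-ol; 7 di-tert-butyl dicarbonate
Product: 8 tert-butyl (3S)-1-[4-(benzyloxy)-3-methoxyphenyl]hex-5-en-3-yl carbonate
Conditions: Boc2O (1.5 equiv), 4-(dimethylamino)pyridine (0.3 equiv), MeCN, rt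
Reagents that add atoms: di-tert-butyl dicarbonate, CC(C)(C)OC(=O)OC(=O)OC(C)(C)C
Why: Nucleophile-catalysed acylation of the secondary alcohol (O-Boc formation), which does not touch the C3–O bond and so keeps the configuration.

Step 5
Reactants: 8 tert-butyl (3S)-1-[4-(benzyloxy)-3-methoxyphenyl]hex-5-en-3-yl carbonate; 9 iodine monobromide
Product: 10 (4S,6S)-6-{2-[4-(benzyloxy)-3-methoxyphenyl]ethyl}-4-(iodomethyl)-1,3-dioxan-2-one (cis)
Conditions: IBr (1.3 equiv, 1 M in CH2Cl2), PhMe, −85 °C; then aq. Na2S2O3/NaHCO3
Reagents that add atoms: iodine monobromide, IBr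
Why: IBr adds reversibly to the terminal C5=C6 alkene to give an iodonium ion, the carbonyl oxygen of the tert-butyl carbonate opens it at the internal carbon C5, and the resulting 2-tert-butoxy-1,3-dioxan-2-ylium ion loses its tert-butyl group as tert-butyl bromide; this is the known iodocarbonate cyclisation of homoallylic tert-butyl carbonates. The 1,3-dioxan-2-one ring closes in the 6-exo mode and the step makes the C5–O and C6–I bonds. The new stereocentre C5 is controlled by the existing C3 centre: in the chair-like transition state the arylethyl group on C3 and the iodonium-bearing CH2 on C5 both lie equatorial, which leads to the cis (4S,6S) carbonate, the syn arrangement of O3 and O5. The step needs cis over trans selectivity, which that equatorial preference should secure under kinetic control at −85 °C, a temperature at which IBr is still reactive enough. It also needs the alkene to react before the benzyloxy-methoxy-substituted ring, which the intramolecular capture by the tethered carbonate at low temperature in a non-polar solvent should secure.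

Step 6
Reactants: 10 (4S,6S)-6-{2-[4-(benzyloxy)-3-methoxyphenyl]ethyl}-4-(iodomethyl)-1,3-dioxan-2-one
Product: 12 (2S)-4-[4-(benzyloxy)-3-methoxyphenyl]-1-[(2S)-oxiran-2-yl]butan-2-ol, via iodo diol 11 (not isolated)
Conditions: K2CO3 (3 equiv), MeOH, 0 °C → rt
Reagents that add atoms: none
Why: Base-mediated methanolysis of the cyclic carbonate frees both hydroxyls and the C5 alkoxide displaces iodide on C6 in an intramolecular Williamson (3-exo-tet) closure that is much faster than tetrahydrofuran formation from O3, so no bond at C3 or C5 is broken and both centres keep their configuration.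

Step 7
Reactants: 12 (2S)-4-[4-(benzyloxy)-3-methoxyphenyl]-1-[(2S)-oxiran-2-yl]butan-2-ol; 13 octylmagnesium bromide
Product: 14 (3S,5R)-1-[4-(benzyloxy)-3-methoxyphenyl]tetradecane-3,5-diol
Conditions: n-C8H17MgBr (3.5 equiv), CuI (15 mol%), THF, −40 → −20 °C; then sat. aq. NH4Cl
Reagents that add atoms: octylmagnesium bromide, CCCCCCCC[Mg]Br
Why: Copper-catalysed Grignard opening of a terminal epoxide, in which the first equivalent of reagent deprotonates the C3 hydroxyl and the octylcuprate then attacks the unhindered C6 in an SN2 manner, forming the C6–C7 bond without touching C3 or C5.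

Step 8
Reactants: 14 (3S,5R)-1-[4-(benzyloxy)-3-methoxyphenyl]tetradecane-3,5-diol
Product: 15 (3S,5R)-1-(4-hydroxy-3-methoxyphenyl)tetradecane-3,5-diol
Conditions: H2 (1 atm), 10% Pd/C, EtOAc/EtOH, rt
Reagents that add atoms: none
Why: Catalytic hydrogenolysis cleaves only the benzylic C–O bond of the aryl benzyl ether, while the secondary alcohols, the aryl methyl ether and both stereocentres are inert under these conditions.

**Compound list**

1 | dihydroconiferyl alcohol, 4-(3-hydroxypropyl)-2-methoxyphenol | OCCCc1ccc(O)c(OC)c1 | starting material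
2 | benzyl bromide | BrCc1ccccc1 | starting material
3 | 3-[4-(benzyloxy)-3-methoxyphenyl]propan-1-ol | OCCCc1ccc(OCc2ccccc2)c(OC)c1 | intermediate
4 | 3-[4-(benzyloxy)-3-methoxyphenyl]propanal | O=CCCc1ccc(OCc2ccccc2)c(OC)c1 | intermediate
5 | allyltributylstannane | C=CC[Sn](CCCC)(CCCC)CCCC | starting material
6 | (3S)-1-[4-(benzyloxy)-3-methoxyphenyl]hex-5-en-3-ol | C=CC[C@@H](O)CCc1ccc(OCc2ccccc2)c(OC)c1 | intermediate
7 | di-tert-butyl dicarbonate | CC(C)(C)OC(=O)OC(=O)OC(C)(C)C | starting material
8 | tert-butyl (3S)-1-[4-(benzyloxy)-3-methoxyphenyl]hex-5-en-3-yl carbonate | C=CC[C@@H](OC(=O)OC(C)(C)C)CCc1ccc(OCc2ccccc2)c(OC)c1 | intermediate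
9 | iodine monobromide | IBr | starting material
10 | (4S,6S)-6-{2-[4-(benzyloxy)-3-methoxyphenyl]ethyl}-4-(iodomethyl)-1,3-dioxan-2-one (cis) | IC[C@@H]1C[C@@H](OC(=O)O1)CCc2ccc(OCc3ccccc3)c(OC)c2 | intermediate
11 | (2S,4S)-6-[4-(benzyloxy)-3-methoxyphenyl]-1-iodohexane-2,4-diol | IC[C@@H](O)C[C@@H](O)CCc1ccc(OCc2ccccc2)c(OC)c1 | intermediate
12 | (2S)-4-[4-(benzyloxy)-3-methoxyphenyl]-1-[(2S)-oxiran-2-yl]butan-2-ol | C1O[C@H]1C[C@@H](O)CCc2ccc(OCc3ccccc3)c(OC)c2 | intermediate
13 | octylmagnesium bromide | CCCCCCCC[Mg]Br | starting material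
14 | (3S,5R)-1-[4-(benzyloxy)-3-methoxyphenyl]tetradecane-3,5-diol | CCCCCCCCC[C@@H](O)C[C@@H](O)CCc1ccc(OCc2ccccc2)c(OC)c1 | intermediate
15 | (3S,5R)-1-(4-hydroxy-3-methoxyphenyl)tetradecane-3,5-diol | CCCCCCCCC[C@@H](O)C[C@@H](O)CCc1ccc(O)c(OC)c1 | target

**Step count**

Total: 8 steps. Longest linear sequence: 8 steps (1 → 15).

**Steps most likely to fail**

1. Step 5. Electrophilic halogenation of the electron-rich benzyloxy-methoxy ring by IBr could compete with the alkene, or the cis preference of the ring closure could erode if the iodonium ion equilibrates at higher temperature. The fallback sets out from 6, uses no halogen electrophile and comes back at 15.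
   - Cross-metathesis of 6 with methyl acrylate (second-generation Grubbs catalyst RuCl2(=CHPh)(PCy3)(H2IMes), CH2Cl2, 40 °C) should give methyl (2E,5S)-7-[4-(benzyloxy)-3-methoxyphenyl]-5-hydroxyhept-2-enoate F1.
   - Benzaldehyde and KOtBu in THF at 0 °C convert the C3 hydroxyl into a hemiacetal alkoxide that adds to C5 in an intramolecular oxa-Michael reaction under thermodynamic control. This should give the all-cis acetal methyl 2-[(2S,4S,6S)-6-{2-[4-(benzyloxy)-3-methoxyphenyl]ethyl}-2-phenyl-1,3-dioxan-4-yl]acetate F2, with the C5 oxygen syn to O3.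
   - Diisobutylaluminium hydride in CH2Cl2 at −78 °C reduces the ester to 2-[(2S,4S,6S)-6-{2-[4-(benzyloxy)-3-methoxyphenyl]ethyl}-2-phenyl-1,3-dioxan-4-yl]acetaldehyde F3.
   - Wittig olefination with the ylide from heptyltriphenylphosphonium bromide and NaN(SiMe3)2 in THF (−78 °C → rt) completes the chain as (2S,4S,6R)-4-{2-[4-(benzyloxy)-3-methoxyphenyl]ethyl}-6-[(2Z)-non-2-en-1-yl]-2-phenyl-1,3-dioxane F4.
   - Hydrogenation over Pd(OH)2/C in MeOH/EtOAc saturates the alkene and cleaves both the benzylidene acetal and the benzyl ether, giving 15.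

2. Step 7. The Grignard reagent could act as a base or halide donor instead of an alkyl donor (bromohydrin formation through MgBr2, or slow alkyl transfer from the cuprate in the presence of the magnesium alkoxide). The fallback sets out from 12 and comes back at 15.
   - Lithium oct-1-ynide (3 equiv, from oct-1-yne and n-BuLi) with BF3·OEt2 in THF at −78 °C opens the epoxide at C6 and should give (3S,5R)-1-[4-(benzyloxy)-3-methoxyphenyl]tetradec-7-yne-3,5-diol F5.
   - Hydrogenation over 10% Pd/C in EtOAc/EtOH reduces the triple bond and removes the benzyl group in the same operation, giving 15.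

3. Step 3. Enantiofacial discrimination by the titanium catalyst could be incomplete, or turnover with this unbranched aldehyde could be slow, so that the uncatalysed racemic addition takes part. The fallback sets out from 4 and comes back at 6.
   - It replaces Lewis-acid catalysis by reagent control in a Brown allylation. (+)-B-allyldiisopinocampheylborane, the reagent enantiomer derived from (−)-α-pinene and made from (+)-Ipc2BOMe and allylMgBr, is used in Et2O at −78 °C, followed by NaOH/H2O2.
   - The allylborane reacts through a closed six-membered chair transition state and delivers allyl to the Re face of unbranched aldehydes, so it should give 6 directly.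
   - This fallback makes no compound outside the list (F0).

Further compounds
F1 | step 5 | methyl (2E,5S)-7-[4-(benzyloxy)-3-methoxyphenyl]-5-hydroxyhept-2-enoate | COC(=O)/C=C/C[C@@H](O)CCc1ccc(OCc2ccccc2)c(OC)c1
F2 | step 5 | methyl 2-[(2S,4S,6S)-6-{2-[4-(benzyloxy)-3-methoxyphenyl]ethyl}-2-phenyl-1,3-dioxan-4-yl]acetate | O1[C@H](c2ccccc2)O[C@H](CC(=O)OC)C[C@@H]1CCc3ccc(OCc4ccccc4)c(OC)c3
F3 | step 5 | 2-[(2S,4S,6S)-6-{2-[4-(benzyloxy)-3-methoxyphenyl]ethyl}-2-phenyl-1,3-dioxan-4-yl]acetaldehyde | O1[C@H](c2ccccc2)O[C@H](CC=O)C[C@@H]1CCc3ccc(OCc4ccccc4)c(OC)c3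
F4 | step 5 | (2S,4S,6R)-4-{2-[4-(benzyloxy)-3-methoxyphenyl]ethyl}-6-[(2Z)-non-2-en-1-yl]-2-phenyl-1,3-dioxane | O1[C@H](c2ccccc2)O[C@H](C/C=C\CCCCCC)C[C@@H]1CCc3ccc(OCc4ccccc4)c(OC)c3
F5 | step 7 | (3S,5R)-1-[4-(benzyloxy)-3-methoxyphenyl]tetradec-7-yne-3,5-diol | CCCCCCC#CC[C@@H](O)C[C@@H](O)CCc1ccc(OCc2ccccc2)c(OC)c1
F0 | step 3 | none | none
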